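**Assumption:** the target has no stereocentre (it is achiral, with two identical quinone rings on a (CH2)14 tether), so "single enantiomer" simply means this one constitution and no stereocontrol is needed.

**Retrosynthetic overview**
- 9 ⇐ 8 (acid epoxide-to-hydroxyquinone isomerisation) ⇐ 7 (nucleophilic epoxidation): the last ring C–H becomes C–OH.
- 7 ⇐ 6 (O-methylation of the vinylogous acid) ⇐ 5 (para-oxidation of the resorcinol): oxidative tailoring after ring formation.
- 5 ⇐ 4: twofold intramolecular aldol aromatisation of two unreduced triketide chains (terminal CH3 onto the chain-bearing carbonyl). Both benzene rings form at the same time, in the first flask.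
- 4 ⇐ 1 + two molecules of 2 (via dianion 3): two-directional Claisen acylation; the two ester carbons of the C16 diester become the two chain-bearing ring carbons, and 2 supplies the ring C-methyl.

**Route**

Step 1
Reactants: 1 dimethyl hexadecanedioate; 2 3-methylpentane-2,4-dione (5 equiv)
Product: 5 bis-resorcinol 5,5'-(tetradecane-1,14-diyl)bis(2-methylbenzene-1,3-diol), via diketone dianion 3 (not isolated), via bis-triketone 4 (not isolated)
Conditions: 2, LiN(iPr)2 (10 equiv), THF, 0 °C; add 1, 0 °C to rt; then degassed 2 M aq. KOH, 50 °C, Ar; then 2 M HCl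
Reagents that add atoms: none
Why: Claisen acylation of the terminal carbanion of the 1,3-diketone dianion by each ester group builds a 3-methyl-2,4,6-triketone at both chain ends, and in aqueous base each triketone closes by a Collie-type polyketide aldol condensation (terminal CH3, the less hindered donor, onto the carbonyl that was the ester carbon, then dehydration and enolisation) to a 2-methyl-5-alkylresorcinol; no stereocentre is formed.

Step 2
Reactants: 5 bis-resorcinol 5,5'-(tetradecane-1,14-diyl)bis(2-methylbenzene-1,3-diol)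
Product: 6 bis(hydroxyquinone) 6,6'-(tetradecane-1,14-diyl)bis(2-hydroxy-3-methylcyclohexa-2,5-diene-1,4-dione)
Conditions: K2[ON(SO3)2] (5 equiv), aq. KH2PO4 (pH 6), acetone/H2O, 0 °C to rt
Reagents that add atoms: potassium nitrosodisulfonate, [K+].[K+].[O]N(S(=O)(=O)[O-])S(=O)(=O)[O-]
Why: Teuber oxidation, in which the nitroxyl radical oxidises the phenol and delivers oxygen to the free position para to one OH (the two such positions are equivalent by symmetry, and ortho attack leads to the same tautomeric hydroxyquinone), giving the 2-hydroxy-1,4-benzoquinone with the remaining C–H next to the chain.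

Step 3
Reactants: 6 bis(hydroxyquinone) 6,6'-(tetradecane-1,14-diyl)bis(2-hydroxy-3-methylcyclohexa-2,5-diene-1,4-dione)
Product: 7 bis(methoxyquinone) 6,6'-(tetradecane-1,14-diyl)bis(2-methoxy-3-methylcyclohexa-2,5-diene-1,4-dione)
Conditions: MeOH/CH2Cl2, H2SO4 (cat.), 60 °C
Reagents that add atoms: methanol, CO
Why: vinylogous Fischer esterification, since the hydroxyquinone OH is a vinylogous carboxylic acid and is the only hydroxyl in each ring, so acid-catalysed addition–elimination of methanol gives the more stable 2-methoxy-1,4-quinone with the OMe next to the ring methyl.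

Step 4
Reactants: 7 bis(methoxyquinone) 6,6'-(tetradecane-1,14-diyl)bis(2-methoxy-3-methylcyclohexa-2,5-diene-1,4-dione)
Product: 8 bis(epoxyquinone) 1,1'-(tetradecane-1,14-diyl)bis(3-methoxy-4-methyl-7-oxabicyclo[4.1.0]hept-3-ene-2,5-dione)
Conditions: tBuOOH (2.5 equiv, in decane), DBU (0.3 equiv), CH2Cl2, 0 °C
Reagents that add atoms: tert-butyl hydroperoxide, CC(C)(C)OO
Why: Weitz–Scheffer nucleophilic epoxidation, in which tBuOO– adds to the unsubstituted carbon of the electron-poor C(H)=C(alkyl) bond while the methoxy/methyl-substituted bond is a deactivated vinylogous ester; the cis-epoxide stereocentres form as a racemic/meso mixture and are erased in step 5.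

Step 5
Reactants: 8 bis(epoxyquinone) 1,1'-(tetradecane-1,14-diyl)bis(3-methoxy-4-methyl-7-oxabicyclo[4.1.0]hept-3-ene-2,5-dione)
Product: 9 target 3,3'-(tetradecane-1,14-diyl)bis(2-hydroxy-5-methoxy-6-methylcyclohexa-2,5-diene-1,4-dione)
Conditions: conc. H2SO4, 0 °C, 10 min; then ice/H2O
Reagents that add atoms: none
Why: acid-catalysed epoxyquinone-to-hydroxyquinone isomerisation (the classical conversion of 2-alkylnaphthoquinone oxides into 2-hydroxy-3-alkylnaphthoquinones), in which the protonated epoxide opens and the epoxide C–H is lost, leaving OH on the carbon next to the chain.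

**Compound list**
1 | dimethyl hexadecanedioate | COC(=O)CCCCCCCCCCCCCCC(=O)OC | starting material
2 | 3-methylpentane-2,4-dione | CC(=O)C(C)C(C)=O | starting material
3 | dilithium 3-methylpenta-1,3-diene-2,4-diolate (1,3-dianion of 2) | [Li+].[Li+].C=C([O-])C(C)=C(C)[O-] | intermediate
4 | 3,24-dimethylhexacosane-2,4,6,21,23,25-hexaone (bis-triketone, present in the flask as its lithium enolates; neutral form drawn) | CC(=O)C(C)C(=O)CC(=O)CCCCCCCCCCCCCCC(=O)CC(=O)C(C)C(C)=O | intermediate
5 | 5,5'-(tetradecane-1,14-diyl)bis(2-methylbenzene-1,3-diol) | Cc1c(O)cc(CCCCCCCCCCCCCCc2cc(O)c(C)c(O)c2)cc1O | intermediate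
6 | 6,6'-(tetradecane-1,14-diyl)bis(2-hydroxy-3-methylcyclohexa-2,5-diene-1,4-dione) | CC1=C(O)C(=O)C(CCCCCCCCCCCCCCC2=CC(=O)C(C)=C(O)C2=O)=CC1=O | intermediate
7 | 6,6'-(tetradecane-1,14-diyl)bis(2-methoxy-3-methylcyclohexa-2,5-diene-1,4-dione) | COC1=C(C)C(=O)C=C(CCCCCCCCCCCCCCC2=CC(=O)C(C)=C(OC)C2=O)C1=O | intermediate
8 | 1,1'-(tetradecane-1,14-diyl)bis(3-methoxy-4-methyl-7-oxabicyclo[4.1.0]hept-3-ene-2,5-dione), each epoxide cis-fused, racemic/meso diastereomer mixture (configuration not controlled, not needed) | COC1=C(C)C(=O)C2OC2(CCCCCCCCCCCCCCC34OC3C(=O)C(C)=C(OC)C4=O)C1=O | intermediate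
9 | 3,3'-(tetradecane-1,14-diyl)bis(2-hydroxy-5-methoxy-6-methylcyclohexa-2,5-diene-1,4-dione), achiral | COC1=C(C)C(=O)C(O)=C(CCCCCCCCCCCCCCC2=C(O)C(=O)C(C)=C(OC)C2=O)C1=O | target

**Step count**
Total steps: 5. Longest linear sequence: 5 (1 + 2 → 5 → 6 → 7 → 8 → 9).

**Steps most likely to fail, with fallbacks**

Step 1 (twofold Claisen/aldol cascade). The chain α-CH2 can compete with the terminal CH3 as aldol donor, which would give a 4,5-dimethyl-6-alkylresorcinol isomer. Hot alkali can also cleave the triketone by retro-Claisen reaction, and both ends must react correctly. The fallback activates the donor carbon with an ester, as in the thioester-bound tetraketide. It sets out from 2 (with 1 as partner) and returns at 5. The dianion of 2 (LiN(iPr)2, 2 equiv) is trapped with dimethyl carbonate to give methyl 4-methyl-3,5-dioxohexanoate F1. Its trianion (LiN(iPr)2, 3 equiv) is acylated at the terminal methyl by 1 to give dimethyl 4,25-dimethyl-3,5,7,22,24,26-hexaoxooctacosanedioate F2. The aldol donor is now a doubly activated β-keto-ester methylene, so mild aqueous base (pH 9–10) closes both rings with only one possible regiochemistry, giving dimethyl 6,6'-(tetradecane-1,14-diyl)bis(2,4-dihydroxy-3-methylbenzoate) F3. Saponification with decarboxylation (KOH, ethylene glycol/H2O, 150 °C, then HCl) gives 5.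

Step 2 (nitrosodisulfonate oxidation). The lipophilic bis-resorcinol is poorly soluble in the aqueous medium, and hydroxyquinones with a free ring position can over-oxidise or dimerise. The fallback installs the oxygen by C-formylation and Dakin oxidation instead of radical oxidation. It sets out from 5 and returns at 6. Vilsmeier formylation (POCl3, DMF, then H2O) at the only activated position gives 6,6'-(tetradecane-1,14-diyl)bis(2,4-dihydroxy-3-methylbenzaldehyde) F4. Dakin oxidation (H2O2, aq. NaOH, 0 °C) gives 6,6'-(tetradecane-1,14-diyl)bis(3-methylbenzene-1,2,4-triol) F5. Stirring F5 under air in pH 8 buffer oxidises the para-dihydroxy pair and gives 6.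

Step 5 (acid isomerisation of the epoxide). Cold concentrated H2SO4 may cleave the vinylogous methyl ester or cause acyl shift and ring contraction. The fallback avoids the epoxide altogether by Thiele–Winter acetoxylation. It sets out from 7 and returns at 9. Treatment of 7 with Ac2O and catalytic H2SO4 at rt adds acetate at the only ring C–H and gives the hexaacetate 3,3'-(tetradecane-1,14-diyl)bis(5-methoxy-6-methylbenzene-1,2,4-triyl) hexaacetate F6. Methanolysis (K2CO3, degassed MeOH) gives 3,3'-(tetradecane-1,14-diyl)bis(5-methoxy-6-methylbenzene-1,2,4-triol) F7. Admitting air and then acidifying oxidises the para-dihydroxy pair of F7 and gives 9.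

Further compounds
F1 | step 1 | methyl 4-methyl-3,5-dioxohexanoate | COC(=O)CC(=O)C(C)C(C)=O
F2 | step 1 | dimethyl 4,25-dimethyl-3,5,7,22,24,26-hexaoxooctacosanedioate | COC(=O)CC(=O)C(C)C(=O)CC(=O)CCCCCCCCCCCCCCC(=O)CC(=O)C(C)C(=O)CC(=O)OC
F3 | step 1 | dimethyl 6,6'-(tetradecane-1,14-diyl)bis(2,4-dihydroxy-3-methylbenzoate) | COC(=O)c1c(O)c(C)c(O)cc1CCCCCCCCCCCCCCc1cc(O)c(C)c(O)c1C(=O)OC
F4 | step 2 | 6,6'-(tetradecane-1,14-diyl)bis(2,4-dihydroxy-3-methylbenzaldehyde) | O=Cc1c(O)c(C)c(O)cc1CCCCCCCCCCCCCCc1cc(O)c(C)c(O)c1C=O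
F5 | step 2 | 6,6'-(tetradecane-1,14-diyl)bis(3-methylbenzene-1,2,4-triol) | Cc1c(O)cc(CCCCCCCCCCCCCCc2cc(O)c(C)c(O)c2O)c(O)c1O
F6 | step 5 | 3,3'-(tetradecane-1,14-diyl)bis(5-methoxy-6-methylbenzene-1,2,4-triyl) hexaacetate | COc1c(C)c(OC(C)=O)c(OC(C)=O)c(CCCCCCCCCCCCCCc2c(OC(C)=O)c(OC(C)=O)c(C)c(OC)c2OC(C)=O)c1OC(C)=O
F7 | step 5 | 3,3'-(tetradecane-1,14-diyl)bis(5-methoxy-6-methylbenzene-1,2,4-triol) | COc1c(C)c(O)c(O)c(CCCCCCCCCCCCCCc2c(O)c(O)c(C)c(OC)c2O)c1O
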